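**Numbering used throughout:** lactone O1, C2 (carbonyl), C3, C4, C5; side chain C1'–C10' from the alkylidene carbon to the ether carbon. Compounds 1–28 are defined in the steps and in the compound list.

## Analysis of the target

The target is a monocyclic α-alkylidene γ-butyrolactone whose C3 carries an E-configured exocyclic alkene to a ten-carbon chain, C1'–C10', that ends as an ether of (E)-4-hydroxycinnamyl alcohol. The ring holds two adjacent stereocentres, C4 (S, acetoxy) and C5 (R, 2-methylprop-1-enyl), trans to one another. The third, C3' (R), is a secondary allylic carbinol separated from C4 by the C3=C1' alkene and C2', so the ring cannot be expected to bias it. Four alkenes of fixed geometry must be delivered: C3=C1' (E), the trisubstituted C4'=C5' (E), the neryl alkene C8'=C9' (Z) and the E-styrenyl bond. The sensitive points are the C4 acetate (β to C2 through C3 and expelled by any carbanion character at C3), the alkylidene lactone as a Michael acceptor, the allylic C5–O1 and C3'–O bonds, the acid-labile bis-allylic ether and the phenol. The difficulty lies in the order of events: enolate chemistry at C3 must be finished before the acetate is in place, and C3' must be set by a reagent under conditions that a base-sensitive aldehyde survives. The route rests on one feature: C3' is bonded to C4', the methyl-bearing carbon of the E-trisubstituted C4'=C5' alkene. Syn hydrometalation of a methyl alkyne (CH3–C4'≡C5') gives an alkenylmetal with the metal at C4' cis to the C5' hydrogen, and its addition to a C3' aldehyde makes the bond, the alkene geometry and the carbinol in one operation.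

## Retrosynthetic reasoning

**28 to 27.** The phenol is carried as its tert-butyldimethylsilyl ether and released last. Every other functional group of 28 is already in its final form in 27, so only one mild fluoride step follows the coupling.

**27 to 13 and 24 (C3'–C4').** Cutting here divides the molecule into two halves of similar size. The forward reaction is hydrozirconation of the alkyne 24 to the alkenylzirconium 25, exchange to the alkenylzinc 26, and ligand-controlled addition to the aldehyde 13. It must form the C–C bond, fix the E geometry of C4'=C5' and set C3'. Cutting C2'–C3' or C1'–C2' instead would leave the trisubstituted alkene to be made separately, and would put nucleophilic character next to C3, where the acetate is lost. Two details need care: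
- The methyl and methylene ends of 24 differ little in size. The hydrozirconation is therefore run with a slight excess of the hydride and aged, so that 25 and its regioisomer can equilibrate toward the less hindered C4' position.
- The zirconocene by-product is itself a Lewis acid that promotes unselective addition. The zinc is therefore ligated by a chiral amino thiol and not an amino alcohol, because the softer thiolate stays on zinc.

**13 back to 9.** The β,γ-unsaturated aldehyde 13 is too labile to carry, so it is made by oxidation of the homoallylic alcohol 12 immediately before use. The acetate is placed before the coupling (10 to 11) because afterwards the C3' hydroxyl would compete. It is placed after the alkylidene is built because a C4 acetate cannot coexist with a C3 enolate. This costs a silyl-to-acetyl exchange at C4 (9 to 10 to 11) and the unmasking of the primary alcohol (11 to 12).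

**9 to 5 and 6 (C3=C1').** The alkylidene is opened by a retro-aldol condensation to the lactone 5 and the three-carbon aldehyde 6. The forward sequence is enolate addition at low temperature (7), then mesylation and E1cB elimination through 8. The C4 oxygen is a silyl ether at this stage, a poor leaving group compared with mesylate.

**5 to 1.** The 2-methylprop-1-enyl group is cut at its double bond to the C5 aldehyde 4, reached from the bis-silyl lactone 3 and the lactone 2. C4 and C5 then map directly onto C3 and C4 of 2-deoxy-D-ribose (1), which has the required trans (erythro) arrangement and absolute configuration. No ring stereocentre has to be created.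

**24 to 23 and 17 (C10'–O).** The ether is cut at the neryl oxygen. A Williamson reaction of the allylic alcohol 23 with the reactive cinnamyl bromide 17 joins two pieces that each carry only one functional handle.

**23 to 18.** The methyl alkyne is the neryl terminus with its isopropylidene group exchanged. The sequence is selective epoxidation of the remote alkene of neryl acetate 18 (19), cleavage to the aldehyde 20, one-carbon homologation to the alkyne with loss of the acetate (via 21 to 22), and C-methylation (23). The Z alkene of nerol is never touched.

**17 to 14.** The bromide comes from the allylic alcohol 16, which is the reduction product of the silylated cinnamate 15, made from the phenol ester 14.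

## Alternatives that were turned down

**Alternative 1: palladium allyl lactonization that sets C5.**
- Disconnection and key step: the C5–O1 bond. The seco acid A2, carrying a tertiary allylic carbonate, is ionized by a zerovalent palladium phosphine catalyst, and the C2 carboxylate closes on the C5 terminus (5-exo) to give A1 with the 2-methylprop-1-enyl alkene formed in the same event.
- For: C5 needs no pre-set configuration, since the π-allyl isomers can funnel to one lactone. It also avoids the epimerizable C5 aldehyde 4 and its Wittig reaction, a weak point of the chosen route; on this point Alternative 1 is stronger.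
- Against: the C5 configuration then depends on 1,2-induction from the C4 silyloxy group in a flexible π-allyl. The product A1 is itself an allylic ester and can re-ionize, so the cis/trans outcome is an equilibrium that cannot be steered. A2 must already contain C3', the E-alkylidene acid and all four alkenes, so it is a long linear precursor. The key step does not address the C3' carbinol and trisubstituted alkene. After A1 the silyl group at C4 must still be exchanged for acetate and a secondary allylic silyl ether removed next to that acetate.
- Comparison: the chosen route takes C4 and C5 from the sugar with certainty, is convergent, and needs one step after the coupling.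

**Alternative 2: palladium cyclocarbonylation of an alkynediol.**
- Disconnection and key step: C2–O1 and C2–C3, with C2 inserted as the carbonyl. The anti-diol alkyne A4 is carbonylated with a palladium diphosphine catalyst; syn acylpalladation and protonolysis give the lactone A3 with the E-alkylidene.
- For: ring, carbonyl and alkylidene geometry arrive in one step, and the C4 hydroxyl of A3 is free for direct acetylation. The chosen route spends four steps (7–10) on the same result, so Alternative 2 is clearly stronger on step economy at the lactone.
- Against: A4 has a propargylic C4 hydroxyl as well as the homopropargylic C5 hydroxyl. Propargylic alcohols under carbonylation conditions can ionize to allenylpalladium species that lead to butenolides, or close to β-lactones. The C5 hydroxyl is also allylic. A4 requires a stereoselective alkynylation to build the anti-diol, and C3' must be set beforehand by a separate method. The end game removes a secondary allylic silyl ether beside the acetate.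
- Comparison: the chosen route offers ring stereocentres that are not in question and a coupling whose selectivity issues (regiochemistry, facial control) are well understood.

**Alternative 3: vinylogous aldol of a lactone dienolate and a neryl enal.**
- Disconnection and key step: C2'–C3'. The silyl dienolate A6 attacks the enal A7 through C2' under a chiral Lewis-base-activated silicon Lewis acid, giving A5.
- For: A7 can be reached from the intact neryl terminus by allylic oxidation of its E-methyl group, shorter than the five steps to 24. The E-trisubstituted alkene is in place before the coupling, so there is no hydrometalation regiochemistry. A conjugated, non-enolizable aldehyde is a better electrophile than the labile aldehyde 13. On these three points Alternative 3 is stronger.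
- Against: A6 carries the C4 silyloxy group β to the nucleophilic carbon framework, and its loss gives an aromatic 2-silyloxyfuran, a strong driving force. Both γ- versus α-attack and the geometry of the re-formed alkylidene must be controlled. The silicon Lewis acid is a risk for the bis-allylic ether. In A5 the C3' hydroxyl is free while C4 is silylated, so the acetate cannot be introduced directly: protection of C3', silyl removal at C4, acetylation and deprotection follow.
- Comparison: the chosen route pays with a longer side-chain synthesis and a delicate aldehyde, but has the acetate in place before the coupling and finishes one step after it.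

Key step: step 19

## Assumptions

- Neryl acetate (18), methyl (E)-4-hydroxycinnamate (14) and 3-(tert-butyldimethylsilyloxy)propanal (6) are taken as purchased materials.
- The (R)-enantiomer of the amino thiol ligand is assumed to direct alkenyl transfer to the Si face of 13, which corresponds to (R) at C3'; if the sense is the opposite, its enantiomer is used.

## Steps

**Step 1**
Reactants: 1 2-deoxy-D-ribose
Product: 2 2-deoxy-D-ribono-1,4-lactone, (4S,5R)-4-hydroxy-5-(hydroxymethyl)oxolan-2-one
Conditions: Br2, H2O, rt
Reagents that add atoms: none
Why: Bromine-water oxidation of the aldose hemiacetal gives the aldonolactone, which for the 2-deoxy sugar is the five-membered lactone; C3 and C4 of the sugar become C4 and C5 of the lactone unchanged.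

**Step 2**
Reactants: 2 2-deoxy-D-ribono-1,4-lactone
Product: 3 (4S,5R)-4-(triethylsilyloxy)-5-[(triethylsilyloxy)methyl]oxolan-2-one
Conditions: TESCl, imidazole, DMF, 0 °C to rt
Reagents that add atoms: chlorotriethylsilane, CC[Si](Cl)(CC)CC
Why: Imidazole-promoted silylation of both hydroxyl groups; the lactone is inert under these conditions.

**Step 3**
Reactants: 3 (4S,5R)-4-(triethylsilyloxy)-5-[(triethylsilyloxy)methyl]oxolan-2-one
Product: 4 (2S,3S)-5-oxo-3-(triethylsilyloxy)oxolane-2-carbaldehyde
Conditions: (COCl)2, DMSO, CH2Cl2, −78 to −40 °C; then Et3N, −78 to 0 °C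
Reagents that add atoms: none
Why: Under Swern conditions the chlorosulfonium reagent cleaves a primary triethylsilyl ether and oxidizes the carbon in the same flask, while the more hindered secondary triethylsilyl ether stays (selective oxidative desilylation); the aldehyde is used crude and cold to avoid epimerization at the carbon next to the ring oxygen.

**Step 4**
Reactants: 4 (2S,3S)-5-oxo-3-(triethylsilyloxy)oxolane-2-carbaldehyde
Product: 5 (4S,5R)-5-(2-methylprop-1-en-1-yl)-4-(triethylsilyloxy)oxolan-2-one
Conditions: i-PrPPh3I, n-BuLi, THF, 0 °C; then 4, −78 to 0 °C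
Reagents that add atoms: isopropyltriphenylphosphonium iodide, CC(C)[P+](c1ccccc1)(c1ccccc1)c1ccccc1.[I-]
Why: Wittig olefination with the non-stabilized isopropylidene ylide; addition to the aldehyde at −78 °C should be faster than deprotonation at C5 and much faster than attack on the lactone carbonyl, so the C5 configuration is retained.

**Step 5**
Reactants: 5 (4S,5R)-5-(2-methylprop-1-en-1-yl)-4-(triethylsilyloxy)oxolan-2-one; 6 3-(tert-butyldimethylsilyloxy)propanal
Product: 7 (3S,4S,5R)-3-[3-(tert-butyldimethylsilyloxy)-1-hydroxypropyl]-5-(2-methylprop-1-en-1-yl)-4-(triethylsilyloxy)oxolan-2-one, mixture of carbinol epimers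
Conditions: LiN(i-Pr)2, THF, −78 °C; then 6, −78 °C; aq. NH4Cl at −78 °C
Reagents that add atoms: none
Why: Aldol addition of the kinetic lithium enolate, which for a β-silyloxy lactone is stable at −78 °C; the electrophile enters anti to the C4 silyloxy group, and the configurations at C3 and at the carbinol are both removed in step 6.

**Step 6**
Reactants: 7 aldol adduct
Product: 9 (3E,4S,5R)-3-[3-(tert-butyldimethylsilyloxy)propylidene]-5-(2-methylprop-1-en-1-yl)-4-(triethylsilyloxy)oxolan-2-one, via C1' mesylate 8 (not isolated)
Conditions: MsCl, Et3N, CH2Cl2, 0 °C; then DBU, 0 °C to rt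
Reagents that add atoms: none
Why: Mesylation followed by E1cB elimination; mesylate is a far better leaving group than the C4 silanolate, so the exocyclic alkene should form, and the stereoconvergent elimination should favour the E isomer with the chain away from the lactone carbonyl.

**Step 7**
Reactants: 9 E-alkylidene lactone bis-silyl ether
Product: 10 (3E,4S,5R)-3-[3-(tert-butyldimethylsilyloxy)propylidene]-4-hydroxy-5-(2-methylprop-1-en-1-yl)oxolan-2-one
Conditions: PPTS (cat.), MeOH/CH2Cl2, 0 °C
Reagents that add atoms: none
Why: Acid-catalysed methanolysis of silyl ethers; a triethylsilyl ether is much more labile than a tert-butyldimethylsilyl ether, so the C4 hydroxyl should be freed while the primary silyl ether stays if the reaction is stopped at conversion.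

**Step 8**
Reactants: 10 C4 alcohol
Product: 11 (2R,3S,4E)-4-[3-(tert-butyldimethylsilyloxy)propylidene]-2-(2-methylprop-1-en-1-yl)-5-oxooxolan-3-yl acetate
Conditions: Ac2O, pyridine, DMAP (cat.), CH2Cl2, 0 °C to rt
Reagents that add atoms: acetic anhydride, CC(=O)OC(C)=O
Why: DMAP-catalysed O-acylation with retention at C4; C3 is now sp2, so no enolate can form to expel the new acetate.

**Step 9**
Reactants: 11 C4 acetate
Product: 12 (2R,3S,4E)-4-(3-hydroxypropylidene)-2-(2-methylprop-1-en-1-yl)-5-oxooxolan-3-yl acetate
Conditions: HF·pyridine, pyridine, THF, 0 °C to rt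
Reagents that add atoms: none
Why: Buffered fluoride cleavage of the primary silyl ether; the acetate, the lactone and the alkenes are inert to these weakly acidic conditions.

**Step 10**
Reactants: 12 homoallylic alcohol
Product: 13 (2R,3S,4E)-2-(2-methylprop-1-en-1-yl)-5-oxo-4-(3-oxopropylidene)oxolan-3-yl acetate
Conditions: Dess–Martin periodinane, NaHCO3, CH2Cl2, 0 °C to rt; filtration, used at once
Reagents that add atoms: none
Why: Dess–Martin oxidation of a homoallylic alcohol under buffered, amine-free conditions gives the β,γ-unsaturated aldehyde without migration of the double bond; the product is not chromatographed and is taken directly into step 19.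

**Step 11**
Reactants: 14 methyl (E)-4-hydroxycinnamate
Product: 15 methyl (E)-3-[4-(tert-butyldimethylsilyloxy)phenyl]prop-2-enoate
Conditions: TBSCl, imidazole, DMF, rt
Reagents that add atoms: tert-butyldimethylsilyl chloride, CC(C)(C)[Si](C)(C)Cl
Why: Standard silylation of the phenol.

**Step 12**
Reactants: 15 silylated cinnamate
Product: 16 (E)-3-[4-(tert-butyldimethylsilyloxy)phenyl]prop-2-en-1-ol
Conditions: i-Bu2AlH, CH2Cl2, −78 °C; aq. potassium sodium tartrate
Reagents that add atoms: none
Why: 1,2-Reduction of the enoate to the allylic alcohol by the aluminium hydride; the alkene geometry and the aryl silyl ether are kept.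

**Step 13**
Reactants: 16 cinnamyl alcohol
Product: 17 (E)-[4-(3-bromoprop-1-en-1-yl)phenoxy](tert-butyl)dimethylsilane
Conditions: CBr4, PPh3, CH2Cl2, −20 to 0 °C
Reagents that add atoms: carbon tetrabromide, BrC(Br)(Br)Br
Why: Appel bromination under neutral conditions, suited to this ionizable electron-rich cinnamyl system; the bromide is used without storage.

**Step 14**
Reactants: 18 neryl acetate, (2Z)-3,7-dimethylocta-2,6-dien-1-yl acetate
Product: 19 (2Z)-6,7-epoxy-3,7-dimethyloct-2-en-1-yl acetate (racemic at the epoxide)
Conditions: mCPBA, CH2Cl2, 0 °C
Reagents that add atoms: 3-chloroperoxybenzoic acid, OOC(=O)c1cccc(Cl)c1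
Why: Prilezhaev epoxidation; the remote trisubstituted alkene is the more electron-rich, the 2,3-alkene being deactivated by the allylic acetate.

**Step 15**
Reactants: 19 epoxide
Product: 20 (2Z)-3-methyl-6-oxohex-2-en-1-yl acetate
Conditions: H5IO6, THF/Et2O, 0 °C
Reagents that add atoms: none
Why: Periodic acid opens the epoxide to the glycol and cleaves it (Malaprade-type cleavage) to the aldehyde; the Z alkene and the acetate are untouched.

**Step 16**
Reactants: 20 aldehyde
Product: 22 (2Z)-3-methylhept-2-en-6-yn-1-ol, via enyne acetate 21 (not isolated)
Conditions: dimethyl (1-diazo-2-oxopropyl)phosphonate, K2CO3, MeOH, 0 °C to rt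
Reagents that add atoms: dimethyl (1-diazo-2-oxopropyl)phosphonate, COP(=O)(OC)C(=[N+]=[N-])C(C)=O
Why: Ohira–Bestmann variant of the Seyferth–Gilbert homologation converts the aldehyde to the terminal alkyne; the same K2CO3/MeOH medium methanolyses the allylic acetate, so protecting-group removal costs no extra step.

**Step 17**
Reactants: 22 enynol
Product: 23 (2Z)-3-methyloct-2-en-6-yn-1-ol
Conditions: n-BuLi (2.1 equiv), THF, −78 to 0 °C; MeI (1.1 equiv), −78 °C to rt; H2O
Reagents that add atoms: iodomethane, CI
Why: Alkylation of the alkoxide–acetylide dianion; the lithium acetylide is methylated at carbon while the lithium alkoxide is inert to MeI in THF.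

**Step 18**
Reactants: 23 methyl enynol; 17 cinnamyl bromide
Product: 24 tert-butyldimethyl{4-[(1E)-3-{[(2Z)-3-methyloct-2-en-6-yn-1-yl]oxy}prop-1-en-1-yl]phenoxy}silane
Conditions: NaH, THF, 0 °C; then 17, n-Bu4NI (cat.), 0 °C to rt
Reagents that add atoms: none
Why: Williamson etherification; SN2 displacement at the primary allylic bromide is fast at 0 °C, which limits silyl transfer from the aryl silyl ether and attack at the benzylic terminus.

**Step 19**
Reactants: 24 neryl cinnamyl ether 2-alkyne; 13 lactone aldehyde
Product: 27 (2R,3S,4E)-4-[(3R,4E,8Z)-10-{[(2E)-3-[4-(tert-butyldimethylsilyloxy)phenyl]prop-2-en-1-yl]oxy}-3-hydroxy-4,8-dimethyldeca-4,8-dien-1-ylidene]-2-(2-methylprop-1-en-1-yl)-5-oxooxolan-3-yl acetate, via alkenylzirconocene chloride 25 (not isolated), via alkenyl(methyl)zinc 26 (not isolated)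
Conditions: Cp2Zr(H)Cl (1.1 equiv on 24), THF, rt; evaporate, toluene; Me2Zn, −65 °C; (R)-2-[1-(dimethylamino)ethyl]benzenethiol (15 mol%), then 13, −30 to −20 °C; aq. NH4Cl
Reagents that add atoms: none
Why: Cp2Zr(H)Cl adds H and Zr syn across the C4'≡C5' triple bond of 24, the metal settling at the methyl-bearing C4' (a slight excess of the hydride lets 25 and its C5' regioisomer equilibrate toward the less hindered position), so that the C5' hydrogen is cis to the metal and C6' is trans, which is the E geometry of the target. Me2Zn exchanges zirconium for zinc with retention to give 26, and the amino thiol-ligated zinc species transfers the alkenyl group to the Si face of the aldehyde carbon of 13, forming C3'–C4' and the (R)-carbinol; the closest known reaction type is hydrozirconation, zinc transmetalation and catalytic asymmetric alkenylation of an aldehyde. No ring is closed. C3' is controlled by the ligand alone, the ring stereocentres being too remote to interfere, and since 13 is a single enantiomer any leakage should appear as a separable C3' epimer. The thiol is chosen over an amino alcohol because the thiolate stays on zinc in the presence of the oxophilic zirconocene by-product, whose own Lewis acidity would otherwise drive an unselective addition. Chemoselectivity rests on the alkyne reacting with the zirconium hydride much faster than the trisubstituted and trans-disubstituted alkenes of 24, and on the weak basicity and low ester reactivity of the alkenyl(methyl)zinc, which should leave the lactone, the C4 acetate and the enolizable C2' methylene of 13 untouched at −30 °C. Alkenyl transfer is expected to outpace methyl transfer from the mixed zinc reagent.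

**Step 20**
Reactants: 27 aryl silyl ether of the target
Product: 28 target, (2R,3S,4E)-4-[(3R,4E,8Z)-3-hydroxy-10-{[(2E)-3-(4-hydroxyphenyl)prop-2-en-1-yl]oxy}-4,8-dimethyldeca-4,8-dien-1-ylidene]-2-(2-methylprop-1-en-1-yl)-5-oxooxolan-3-yl acetate
Conditions: TBAF, AcOH, THF, 0 °C
Reagents that add atoms: none
Why: Fluoride cleavage of the aryl silyl ether, which is far faster than any reaction at the alkyl acetate; acetic acid buffers the phenoxide so that the acetate, the lactone and the allylic carbinol are not exposed to base.

## Compound list

1 | 2-deoxy-D-ribose, (3S,4R)-3,4,5-trihydroxypentanal | O=CC[C@H](O)[C@H](O)CO | starting material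
2 | 2-deoxy-D-ribono-1,4-lactone, (4S,5R)-4-hydroxy-5-(hydroxymethyl)oxolan-2-one | O[C@H]1CC(=O)O[C@@H]1CO | intermediate
3 | (4S,5R)-4-(triethylsilyloxy)-5-[(triethylsilyloxy)methyl]oxolan-2-one | CC[Si](CC)(CC)O[C@H]1CC(=O)O[C@@H]1CO[Si](CC)(CC)CC | intermediate
4 | (2S,3S)-5-oxo-3-(triethylsilyloxy)oxolane-2-carbaldehyde | CC[Si](CC)(CC)O[C@H]1CC(=O)O[C@@H]1C=O | intermediate
5 | (4S,5R)-5-(2-methylprop-1-en-1-yl)-4-(triethylsilyloxy)oxolan-2-one | CC[Si](CC)(CC)O[C@H]1CC(=O)O[C@@H]1C=C(C)C | intermediate
6 | 3-(tert-butyldimethylsilyloxy)propanal | O=CCCO[Si](C)(C)C(C)(C)C | starting material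
7 | (3S,4S,5R)-3-[3-(tert-butyldimethylsilyloxy)-1-hydroxypropyl]-5-(2-methylprop-1-en-1-yl)-4-(triethylsilyloxy)oxolan-2-one, carbinol epimers | CC[Si](CC)(CC)O[C@H]1[C@H](C(O)CCO[Si](C)(C)C(C)(C)C)C(=O)O[C@@H]1C=C(C)C | intermediate
8 | C1' methanesulfonate of 7 | CC[Si](CC)(CC)O[C@H]1[C@H](C(OS(C)(=O)=O)CCO[Si](C)(C)C(C)(C)C)C(=O)O[C@@H]1C=C(C)C | intermediate
9 | (3E,4S,5R)-3-[3-(tert-butyldimethylsilyloxy)propylidene]-5-(2-methylprop-1-en-1-yl)-4-(triethylsilyloxy)oxolan-2-one | CC[Si](CC)(CC)O[C@H]1/C(=C\CCO[Si](C)(C)C(C)(C)C)C(=O)O[C@@H]1C=C(C)C | intermediate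
10 | (3E,4S,5R)-3-[3-(tert-butyldimethylsilyloxy)propylidene]-4-hydroxy-5-(2-methylprop-1-en-1-yl)oxolan-2-one | O[C@H]1/C(=C\CCO[Si](C)(C)C(C)(C)C)C(=O)O[C@@H]1C=C(C)C | intermediate
11 | (2R,3S,4E)-4-[3-(tert-butyldimethylsilyloxy)propylidene]-2-(2-methylprop-1-en-1-yl)-5-oxooxolan-3-yl acetate | CC(=O)O[C@H]1/C(=C\CCO[Si](C)(C)C(C)(C)C)C(=O)O[C@@H]1C=C(C)C | intermediate
12 | (2R,3S,4E)-4-(3-hydroxypropylidene)-2-(2-methylprop-1-en-1-yl)-5-oxooxolan-3-yl acetate | CC(=O)O[C@H]1/C(=C\CCO)C(=O)O[C@@H]1C=C(C)C | intermediate
13 | (2R,3S,4E)-2-(2-methylprop-1-en-1-yl)-5-oxo-4-(3-oxopropylidene)oxolan-3-yl acetate | CC(=O)O[C@H]1/C(=C\CC=O)C(=O)O[C@@H]1C=C(C)C | intermediate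
14 | methyl (E)-4-hydroxycinnamate | COC(=O)/C=C/c1ccc(O)cc1 | starting material
15 | methyl (E)-3-[4-(tert-butyldimethylsilyloxy)phenyl]prop-2-enoate | COC(=O)/C=C/c1ccc(O[Si](C)(C)C(C)(C)C)cc1 | intermediate
16 | (E)-3-[4-(tert-butyldimethylsilyloxy)phenyl]prop-2-en-1-ol | OC/C=C/c1ccc(O[Si](C)(C)C(C)(C)C)cc1 | intermediate
17 | (E)-[4-(3-bromoprop-1-en-1-yl)phenoxy](tert-butyl)dimethylsilane | BrC/C=C/c1ccc(O[Si](C)(C)C(C)(C)C)cc1 | intermediate
18 | neryl acetate, (2Z)-3,7-dimethylocta-2,6-dien-1-yl acetate | CC(C)=CCC/C(C)=C\COC(C)=O | starting material
19 | (2Z)-6,7-epoxy-3,7-dimethyloct-2-en-1-yl acetate, racemic at the epoxide | CC1(C)OC1CC/C(C)=C\COC(C)=O | intermediate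
20 | (2Z)-3-methyl-6-oxohex-2-en-1-yl acetate | O=CCC/C(C)=C\COC(C)=O | intermediate
21 | (2Z)-3-methylhept-2-en-6-yn-1-yl acetate | C#CCC/C(C)=C\COC(C)=O | intermediate
22 | (2Z)-3-methylhept-2-en-6-yn-1-ol | C#CCC/C(C)=C\CO | intermediate
23 | (2Z)-3-methyloct-2-en-6-yn-1-ol | CC#CCC/C(C)=C\CO | intermediate
24 | tert-butyldimethyl{4-[(1E)-3-{[(2Z)-3-methyloct-2-en-6-yn-1-yl]oxy}prop-1-en-1-yl]phenoxy}silane | CC#CCC/C(C)=C\COC/C=C/c1ccc(O[Si](C)(C)C(C)(C)C)cc1 | intermediate
25 | (E)-alkenylzirconocene chloride from 24, zirconium at C4' trans to C6' | Cl[Zr](C1C=CC=C1)(C1C=CC=C1)/C(C)=C/CC/C(C)=C\COC/C=C/c1ccc(O[Si](C)(C)C(C)(C)C)cc1 | intermediate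
26 | (E)-alkenyl(methyl)zinc from 25, zinc at C4' trans to C6' | C[Zn]/C(C)=C/CC/C(C)=C\COC/C=C/c1ccc(O[Si](C)(C)C(C)(C)C)cc1 | intermediate
27 | aryl tert-butyldimethylsilyl ether of the target, (3'R) | CC(=O)O[C@H]1/C(=C\C[C@@H](O)/C(C)=C/CC/C(C)=C\COC/C=C/c2ccc(O[Si](C)(C)C(C)(C)C)cc2)C(=O)O[C@@H]1C=C(C)C | intermediate
28 | (2R,3S,4E)-4-[(3R,4E,8Z)-3-hydroxy-10-{[(2E)-3-(4-hydroxyphenyl)prop-2-en-1-yl]oxy}-4,8-dimethyldeca-4,8-dien-1-ylidene]-2-(2-methylprop-1-en-1-yl)-5-oxooxolan-3-yl acetate | CC(=O)O[C@H]1/C(=C\C[C@@H](O)/C(C)=C/CC/C(C)=C\COC/C=C/c2ccc(O)cc2)C(=O)O[C@@H]1C=C(C)C | target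

## Step count and risk

Total: 20 steps. Longest linear sequence: 12 steps (steps 1–10, 19, 20). The alkyne branch is steps 14–18 and the bromide branch steps 11–13.

**Step 19 (key step).** Three processes may fail.
- Regiocontrol in the hydrozirconation may be incomplete: methyl and methylene differ only modestly, so part of the zirconium may end at C5' and give a constitutional isomer. The excess hydride needed for equilibration may also slowly attack the cinnamyl alkene.
- Facial control may be insufficient, because 13 is an α-unbranched aliphatic aldehyde and achiral zirconocene species compete with the ligated zinc pathway.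
- The C2' methylene of 13 may be enolized toward C3, with loss of the C4 acetate.

Fallback: the route sets out from 24 and 13 and returns at 27. Hydrozirconation of 24 followed by iodinolysis with I2 gives the (E)-vinyl iodide F1, from which the regioisomer is removed by chromatography. F1 and 13 are joined under CrCl2 with catalytic NiCl2 in DMSO (Nozaki–Hiyama–Kishi coupling, non-basic and tolerant of esters and enolizable aldehydes) to give the C3'-epimeric alcohols F2. Dess–Martin oxidation gives the enone F3. Reduction with (S)-2-methyl-CBS-oxazaborolidine and catecholborane, with the alkenyl group as the larger substituent, is expected to give the (R)-carbinol 27.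

**Step 3.** During the amine-mediated warm-up the aldehyde may lose the C4 silyloxy group by β-elimination or epimerize at C5, and the differentiation of the two silyl ethers may be incomplete. Fallback: from 3, selective hydrolysis of the primary silyl ether (AcOH/THF/H2O, 0 °C) gives the primary alcohol F4, which is oxidized with Dess–Martin periodinane and NaHCO3 to rejoin the route at 4.

**Step 4.** The basic ylide may deprotonate C5 of 4 (epimerization, or elimination of silanolate) faster than it adds. Fallback: from 4, non-basic methylenation with Zn/CH2Br2/TiCl4 gives the 5-vinyl lactone F5, and cross-metathesis with 2-methylbut-2-ene using the second-generation Grubbs catalyst installs the trisubstituted alkene and returns to 5.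

**Step 6.** The enolate formed during elimination may expel the ring silanolate (butenolide formation) instead of the mesylate, or E/Z control may be poor. Fallback: from 5, C-phosphorylation (LiN(i-Pr)2, ClP(O)(OEt)2, then further base to drive the 1,3-phosphoryl shift) gives the α-phosphono lactone F6, whose Horner–Wadsworth–Emmons reaction with 6 gives the alkylidene directly and returns to 9.

**Step 7.** Discrimination between the secondary triethylsilyl ether and the primary tert-butyldimethylsilyl ether may be incomplete. Fallback: from 9, both silyl groups are removed with HF·pyridine to give the diol F7, and the primary hydroxyl alone is resilylated (TBSCl, imidazole, CH2Cl2, −20 °C), returning to 10.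

## Further compounds

F1 | step 19 | (E)-vinyl iodide from 24, iodine at C4' | I/C(C)=C/CC/C(C)=C\COC/C=C/c1ccc(O[Si](C)(C)C(C)(C)C)cc1
F2 | step 19 | C3'-epimeric mixture of 27 | CC(=O)O[C@H]1/C(=C\CC(O)/C(C)=C/CC/C(C)=C\COC/C=C/c2ccc(O[Si](C)(C)C(C)(C)C)cc2)C(=O)O[C@@H]1C=C(C)C
F3 | step 19 | C3' enone | CC(=O)O[C@H]1/C(=C\CC(=O)/C(C)=C/CC/C(C)=C\COC/C=C/c2ccc(O[Si](C)(C)C(C)(C)C)cc2)C(=O)O[C@@H]1C=C(C)C
F4 | step 3 | (4S,5R)-5-(hydroxymethyl)-4-(triethylsilyloxy)oxolan-2-one | CC[Si](CC)(CC)O[C@H]1CC(=O)O[C@@H]1CO
F5 | step 4 | (4S,5R)-5-ethenyl-4-(triethylsilyloxy)oxolan-2-one | CC[Si](CC)(CC)O[C@H]1CC(=O)O[C@@H]1C=C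
F6 | step 6 | diethyl [(4R,5R)-5-(2-methylprop-1-en-1-yl)-2-oxo-4-(triethylsilyloxy)oxolan-3-yl]phosphonate | CC[Si](CC)(CC)O[C@H]1C(P(=O)(OCC)OCC)C(=O)O[C@@H]1C=C(C)C
F7 | step 7 | (3E,4S,5R)-4-hydroxy-3-(3-hydroxypropylidene)-5-(2-methylprop-1-en-1-yl)oxolan-2-one | O[C@H]1/C(=C\CCO)C(=O)O[C@@H]1C=C(C)C
A1 | alternative 1 | 4-triethylsilyloxy lactone with silyl ethers at C3' and at the phenol | CC[Si](CC)(CC)O[C@H]1/C(=C\C[C@@H](O[Si](C)(C)C(C)(C)C)/C(C)=C/CC/C(C)=C\COC/C=C/c2ccc(O[Si](C)(C)C(C)(C)C)cc2)C(=O)O[C@@H]1C=C(C)C
A2 | alternative 1 | seco acid with C4 triethylsilyl ether and tertiary allylic methyl carbonate | OC(=O)/C(=C/C[C@@H](O[Si](C)(C)C(C)(C)C)/C(C)=C/CC/C(C)=C\COC/C=C/c1ccc(O[Si](C)(C)C(C)(C)C)cc1)[C@H](O[Si](CC)(CC)CC)/C=C/C(C)(C)OC(=O)OC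
A3 | alternative 2 | 4-hydroxy-3-alkylidene lactone, bis-silyl ether | O[C@H]1/C(=C\C[C@@H](O[Si](C)(C)C(C)(C)C)/C(C)=C/CC/C(C)=C\COC/C=C/c2ccc(O[Si](C)(C)C(C)(C)C)cc2)C(=O)O[C@@H]1C=C(C)C
A4 | alternative 2 | anti C4,C5-diol with the C3–C1' alkyne | O[C@@H](C#CC[C@@H](O[Si](C)(C)C(C)(C)C)/C(C)=C/CC/C(C)=C\COC/C=C/c1ccc(O[Si](C)(C)C(C)(C)C)cc1)[C@H](O)C=C(C)C
A5 | alternative 3 | coupled lactone with free C3' hydroxyl and C4 triethylsilyl ether | CC[Si](CC)(CC)O[C@H]1/C(=C\C[C@@H](O)/C(C)=C/CC/C(C)=C\COC/C=C/c2ccc(O[Si](C)(C)C(C)(C)C)cc2)C(=O)O[C@@H]1C=C(C)C
A6 | alternative 3 | silyl dienolate, 2-(tert-butyldimethylsilyloxy)-3-ethenyl-4,5-dihydrofuran with C4 triethylsilyl ether | CC[Si](CC)(CC)O[C@H]1C(C=C)=C(O[Si](C)(C)C(C)(C)C)O[C@@H]1C=C(C)C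
A7 | alternative 3 | (2E,6Z)-2,6-dimethylocta-2,6-dienal bearing the silylated cinnamyl ether at C8 | O=C/C(C)=C/CC/C(C)=C\COC/C=C/c1ccc(O[Si](C)(C)C(C)(C)C)cc1
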